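## Retrosynthetic overview

1. Target ⇒ ester hydrolysis and substrate-controlled reduction of a C6 ketone (chain numbered C1 = benzylic CH2 to C11 = CMe2OH).
2. C4–C5 bond and the (E)-C2=C3 alkene ⇒ [3,3]-sigmatropic ketal Claisen rearrangement of an allyl vinyl ether built from a cis-oxolanyl methyl ketone (C5–C11) and an aryl isopropenyl carbinol (arene + C1–C4).
3. Oxolane ring (the only ring made; the benzene ring is bought) ⇒ osmium-catalysed oxidative cyclisation, an intramolecular [3+2] cycloaddition, of a 2,3-diol from (R)-linalool.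
4. Aryl carbinol ⇒ benzylic zinc reagent from methyl 4-hydroxy-3-methylbenzoate plus methacrolein.
5. Order: oxolane first (step 3), then fragment union (step 8). C7 is bought, C10 is set by C7 (step 3), C6 is set by C7 (step 9).

Assumption: commercial (R)-(−)-linalool of high enantiomeric purity is the chiral starting material, and its carbinol carbon becomes C7 of the target.

## Route

Step 1
Reactants: 1 (R)-(−)-linalool [(3R)-3,7-dimethylocta-1,6-dien-3-ol]
Product: 2 (2R)-6-methyl-2-(oxiran-2-yl)hept-5-en-2-ol (both oxirane epimers)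
Conditions: VO(acac)2 (2 mol %), t-BuOOH (1.3 equiv), PhMe, 25 → 40 °C
Reagents that add atoms: tert-butyl hydroperoxide, CC(C)(C)OO
Why: Hydroxyl-directed vanadium-catalysed epoxidation (Sharpless–Michaelson type) delivers oxygen to the allylic vinyl group and spares the remote trisubstituted alkene; the new oxirane centre forms unselectively but is erased in step 4, and the linalool carbinol centre is untouched.

Step 2
Reactants: 2 (2R)-6-methyl-2-(oxiran-2-yl)hept-5-en-2-ol
Product: 3 (3R)-3,7-dimethyloct-6-ene-2,3-diol (both C2 epimers)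
Conditions: LiAlH4, THF, 0 °C → rt; H2O/NaOH work-up
Reagents that add atoms: none
Why: SN2 hydride opening of the terminal epoxide at its unhindered CH2 carbon (the other carbon is neopentyl-like) gives the vicinal secondary/tertiary diol that serves as a two-point ligand for osmium.

Step 3
Reactants: 3 (3R)-3,7-dimethyloct-6-ene-2,3-diol
Product: 4 1-[(2R,5S)-5-(2-hydroxypropan-2-yl)-2-methyloxolan-2-yl]ethan-1-ol (both carbinol epimers)
Conditions: K2OsO4·2H2O (5 mol %), pyridine N-oxide (2 equiv), citric acid (0.75 equiv), Cu(OTf)2 (0.5 equiv), MeCN/aq. buffer (pH 6.5), 60 °C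
Reagents that add atoms: pyridine N-oxide, [O-][n+]1ccccc1
Why: In this Donohoe-type oxidative cyclisation the diol binds osmium as a glycolate and, once oxidised to octavalent osmium, its O–Os=O unit adds across the prenyl alkene in an intramolecular [3+2] cycloaddition that closes the oxolane; because the C6 oxygen stays on the metal while the C7 oxygen bonds to C10 and an oxo oxygen to C11, the C6 arm and the new CMe2OH group must be cis, so the bought C7 (R) centre fixes C10 as S.

Step 4
Reactants: 4 1-[(2R,5S)-5-(2-hydroxypropan-2-yl)-2-methyloxolan-2-yl]ethan-1-ol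
Product: 5 1-[(2R,5S)-5-(2-hydroxypropan-2-yl)-2-methyloxolan-2-yl]ethan-1-one
Conditions: nPr4N[RuO4] (5 mol %), N-methylmorpholine N-oxide (1.5 equiv), 4 Å sieves, CH2Cl2, rt
Reagents that add atoms: none
Why: Ley–Griffith oxidation touches only the secondary carbinol (the tertiary alcohol cannot be oxidised), converges both epimers of 4 on one methyl ketone and provides the carbonyl needed for the Claisen step.

Step 5
Reactants: 6 methyl 4-hydroxy-3-methylbenzoate
Product: 7 methyl 4-[(2,2-dimethylpropanoyl)oxy]-3-methylbenzoate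
Conditions: PivCl, Et3N, DMAP (cat.), CH2Cl2, 0 °C → rt
Reagents that add atoms: pivaloyl chloride, CC(C)(C)C(=O)Cl
Why: DMAP-catalysed O-acylation gives a hindered aryl pivalate that tolerates radical bromination, organozinc chemistry, hot weak acid and borohydride, and is removed in the final saponification without a separate step.

Step 6
Reactants: 7 methyl 4-[(2,2-dimethylpropanoyl)oxy]-3-methylbenzoate
Product: 8 methyl 3-(bromomethyl)-4-[(2,2-dimethylpropanoyl)oxy]benzoate
Conditions: NBS (1.05 equiv), AIBN (cat.), PhCF3, 80 °C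
Reagents that add atoms: N-bromosuccinimide, O=C1CCC(=O)N1Br
Why: Wohl–Ziegler radical bromination occurs at the only benzylic C–H position, and the acylated phenol ring is too electron-poor for ring bromination.

Step 7
Reactants: 8 methyl 3-(bromomethyl)-4-[(2,2-dimethylpropanoyl)oxy]benzoate, 9 methacrolein (2-methylprop-2-enal)
Product: 11 methyl 4-[(2,2-dimethylpropanoyl)oxy]-3-(2-hydroxy-3-methylbut-3-en-1-yl)benzoate (racemic), via benzylic zinc bromide 10 (not isolated)
Conditions: Zn dust, LiCl, THF, 0 → 25 °C; then methacrolein, 0 → 25 °C; aq. NH4Cl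
Reagents that add atoms: none
Why: LiCl-promoted zinc insertion gives an ester-tolerant benzylic zinc reagent that adds 1,2 to the enal (Knochel-type addition); the carbinol centre is formed racemic, which is harmless because it is destroyed in step 8.

Step 8
Reactants: 5 1-[(2R,5S)-5-(2-hydroxypropan-2-yl)-2-methyloxolan-2-yl]ethan-1-one, 11 methyl 4-[(2,2-dimethylpropanoyl)oxy]-3-(2-hydroxy-3-methylbut-3-en-1-yl)benzoate
Product: 14 methyl 4-[(2,2-dimethylpropanoyl)oxy]-3-{(2E)-6-[(2R,5S)-5-(2-hydroxypropan-2-yl)-2-methyloxolan-2-yl]-3-methyl-6-oxohex-2-en-1-yl}benzoate, via bicyclic methyl ketal 12 (not isolated), via allyl vinyl ether 13 (not isolated)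
Conditions: HC(OMe)3, PPTS (cat.), MeOH, rt; evaporate; then 11 (1.5 equiv), 2,4-dinitrophenol (10 mol %), xylene, 135 °C, MeOH distilled off
Reagents that add atoms: none
Why: In this ketal Claisen rearrangement (Saucy–Marbet/Faulkner variant) acid-catalysed exchange of the ketal alkoxy groups for alcohol 11 and loss of a proton from C5 (the only α-CH carbon) give the 2-substituted allyl vinyl ether 13, whose [3,3]-sigmatropic shift through a chair with the CH2Ar group equatorial forms the C4–C5 bond and the (E)-trisubstituted alkene without touching C7 or C10.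

Step 9
Reactants: 14 methyl 4-[(2,2-dimethylpropanoyl)oxy]-3-{(2E)-6-[(2R,5S)-5-(2-hydroxypropan-2-yl)-2-methyloxolan-2-yl]-3-methyl-6-oxohex-2-en-1-yl}benzoate
Product: 15 methyl 4-[(2,2-dimethylpropanoyl)oxy]-3-{(2E,6S)-6-hydroxy-6-[(2R,5S)-5-(2-hydroxypropan-2-yl)-2-methyloxolan-2-yl]-3-methylhex-2-en-1-yl}benzoate
Conditions: Zn(BH4)2, Et2O, −30 → 0 °C; aq. NH4Cl
Reagents that add atoms: none
Why: In this chelation-controlled (Cram-chelate) reduction zinc ties the ketone oxygen to the ring oxygen and the cis tertiary hydroxyl, holding C=O syn to the C7–O bond and covering the ring-CH2 face, so hydride is expected to enter from the face flanked by the C7 methyl group and the C7 (R) centre sets C6 as S (anti to the ring C–O bond), while both esters are inert to this reagent.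

Step 10
Reactants: 15 methyl 4-[(2,2-dimethylpropanoyl)oxy]-3-{(2E,6S)-6-hydroxy-6-[(2R,5S)-5-(2-hydroxypropan-2-yl)-2-methyloxolan-2-yl]-3-methylhex-2-en-1-yl}benzoate
Product: 16 4-hydroxy-3-{(2E,6S)-6-hydroxy-6-[(2R,5S)-5-(2-hydroxypropan-2-yl)-2-methyloxolan-2-yl]-3-methylhex-2-en-1-yl}benzoic acid (CNP0247938.3)
Conditions: LiOH (6 equiv), THF/MeOH/H2O, 40 °C; then dilute aq. HCl to pH 3, 0 °C
Reagents that add atoms: LiOH (lithium hydroxide), [Li+].[OH-]
Why: Saponification cleaves the methyl ester and the aryl pivalate in one operation under basic conditions that cannot epimerise any centre or cyclise the ortho-allyl phenol to a chroman.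

## Compound list

1 | (R)-(−)-linalool, (3R)-3,7-dimethylocta-1,6-dien-3-ol | C=C[C@](C)(O)CCC=C(C)C | starting material
2 | (2R)-6-methyl-2-(oxiran-2-yl)hept-5-en-2-ol (both oxirane epimers) | C1OC1[C@](C)(O)CCC=C(C)C | intermediate
3 | (3R)-3,7-dimethyloct-6-ene-2,3-diol (both C2 epimers) | CC(O)[C@](C)(O)CCC=C(C)C | intermediate
4 | 1-[(2R,5S)-5-(2-hydroxypropan-2-yl)-2-methyloxolan-2-yl]ethan-1-ol (both carbinol epimers) | CC(O)[C@@]1(C)CC[C@@H](C(C)(C)O)O1 | intermediate
5 | 1-[(2R,5S)-5-(2-hydroxypropan-2-yl)-2-methyloxolan-2-yl]ethan-1-one | CC(=O)[C@@]1(C)CC[C@@H](C(C)(C)O)O1 | intermediate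
6 | methyl 4-hydroxy-3-methylbenzoate | COC(=O)c1ccc(O)c(C)c1 | starting material
7 | methyl 4-[(2,2-dimethylpropanoyl)oxy]-3-methylbenzoate | COC(=O)c1ccc(OC(=O)C(C)(C)C)c(C)c1 | intermediate
8 | methyl 3-(bromomethyl)-4-[(2,2-dimethylpropanoyl)oxy]benzoate | COC(=O)c1ccc(OC(=O)C(C)(C)C)c(CBr)c1 | intermediate
9 | methacrolein (2-methylprop-2-enal) | CC(=C)C=O | starting material
10 | {2-[(2,2-dimethylpropanoyl)oxy]-5-(methoxycarbonyl)benzyl}zinc bromide | COC(=O)c1ccc(OC(=O)C(C)(C)C)c(C[Zn]Br)c1 | intermediate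
11 | methyl 4-[(2,2-dimethylpropanoyl)oxy]-3-(2-hydroxy-3-methylbut-3-en-1-yl)benzoate (racemic) | COC(=O)c1ccc(OC(=O)C(C)(C)C)c(CC(O)C(C)=C)c1 | intermediate
12 | (1R,5S)-2-methoxy-1,2,4,4-tetramethyl-3,8-dioxabicyclo[3.2.1]octane (both C2 epimers) | CC2(OC)[C@@]1(C)CC[C@@H](C(C)(C)O2)O1 | intermediate
13 | methyl 4-[(2,2-dimethylpropanoyl)oxy]-3-[2-({1-[(2R,5S)-5-(2-hydroxypropan-2-yl)-2-methyloxolan-2-yl]ethenyl}oxy)-3-methylbut-3-en-1-yl]benzoate (both epimers at the allylic carbon) | COC(=O)c1ccc(OC(=O)C(C)(C)C)c(CC(OC(=C)[C@@]2(C)CC[C@@H](C(C)(C)O)O2)C(C)=C)c1 | intermediate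
14 | methyl 4-[(2,2-dimethylpropanoyl)oxy]-3-{(2E)-6-[(2R,5S)-5-(2-hydroxypropan-2-yl)-2-methyloxolan-2-yl]-3-methyl-6-oxohex-2-en-1-yl}benzoate | COC(=O)c1ccc(OC(=O)C(C)(C)C)c(C/C=C(\C)CCC(=O)[C@@]2(C)CC[C@@H](C(C)(C)O)O2)c1 | intermediate
15 | methyl 4-[(2,2-dimethylpropanoyl)oxy]-3-{(2E,6S)-6-hydroxy-6-[(2R,5S)-5-(2-hydroxypropan-2-yl)-2-methyloxolan-2-yl]-3-methylhex-2-en-1-yl}benzoate | COC(=O)c1ccc(OC(=O)C(C)(C)C)c(C/C=C(\C)CC[C@H](O)[C@@]2(C)CC[C@@H](C(C)(C)O)O2)c1 | intermediate
16 | 4-hydroxy-3-{(2E,6S)-6-hydroxy-6-[(2R,5S)-5-(2-hydroxypropan-2-yl)-2-methyloxolan-2-yl]-3-methylhex-2-en-1-yl}benzoic acid | C/C(=C\Cc1cc(C(=O)O)ccc1O)CC[C@H](O)[C@@]1(C)CC[C@@H](C(C)(C)O)O1 | target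

## Step count and risk

Total step count: 10 (seven on the linalool line, three on the aryl branch).
Longest linear sequence: 7 steps (1 → 16 through steps 1, 2, 3, 4, 8, 9, 10).

Steps most likely to fail:

**Step 9 (facial selectivity of the ketone reduction).** The two groups flanking the carbonyl on C7 (methyl and ring CH2) are similar in size, so the ratio and even the sense of induction under zinc chelation are uncertain.

**Step 8 (ketal Claisen between two advanced partners).** Ketal exchange at a hindered α-alkoxy ketone with a hindered secondary allylic alcohol may be slow, and hot acid may erode 11. The fallback is a Carroll rearrangement and sets out from 5 and 11. Alcohol 11 is treated with 1,1'-carbonyldiimidazole to give its imidazole-1-carboxylate F1. The dilithio derivative of 5 (LiN(SiMe3)2, 2.2 equiv, THF, −78 °C) is C-acylated with F1 to give the allyl β-keto ester F2. Heating F2 in xylene at 140 °C triggers the [3,3] shift of its enol form to the β-keto acid F3, which loses CO2 in the same flask and comes back to the route at 14 with the same chair-controlled E geometry.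

**Step 1 (chemoselective epoxidation).** Only hydroxyl direction protects the more nucleophilic trisubstituted alkene, and any attack there leads to linalool oxides. The fallback sets out from 1. Tsuji–Wacker oxidation of the vinyl group (PdCl2, CuCl, O2, DMF/H2O), to which the trisubstituted alkene is inert, gives the hydroxy ketone (3R)-3-hydroxy-3,7-dimethyloct-6-en-2-one F4. Reduction with NaBH4 in MeOH comes back to the route at 3, again as both C2 epimers.

## Further compounds

F1 | step 8 | methyl 4-[(2,2-dimethylpropanoyl)oxy]-3-{2-[(1H-imidazole-1-carbonyl)oxy]-3-methylbut-3-en-1-yl}benzoate (racemic) | COC(=O)c1ccc(OC(=O)C(C)(C)C)c(CC(OC(=O)n2ccnc2)C(C)=C)c1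
F2 | step 8 | methyl 4-[(2,2-dimethylpropanoyl)oxy]-3-[2-({3-[(2R,5S)-5-(2-hydroxypropan-2-yl)-2-methyloxolan-2-yl]-3-oxopropanoyl}oxy)-3-methylbut-3-en-1-yl]benzoate (both epimers at the allylic carbon) | COC(=O)c1ccc(OC(=O)C(C)(C)C)c(CC(OC(=O)CC(=O)[C@@]2(C)CC[C@@H](C(C)(C)O)O2)C(C)=C)c1
F3 | step 8 | (4E)-6-{2-[(2,2-dimethylpropanoyl)oxy]-5-(methoxycarbonyl)phenyl}-2-[(2R,5S)-5-(2-hydroxypropan-2-yl)-2-methyloxolane-2-carbonyl]-4-methylhex-4-enoic acid (both C2 epimers) | COC(=O)c1ccc(OC(=O)C(C)(C)C)c(C/C=C(\C)CC(C(=O)O)C(=O)[C@@]2(C)CC[C@@H](C(C)(C)O)O2)c1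
F4 | step 1 | (3R)-3-hydroxy-3,7-dimethyloct-6-en-2-one | CC(=O)[C@](C)(O)CCC=C(C)C
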